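The readings stem from a simulated flask for substances that don't exist, noise included.

Late partner and late substrate are different delays, so I compare the flasks by how long partner has been in each.

| flask | substrate | partner | capture agent | remark | time |
|---|---|---|---|---|---|
| violet | 10 mM | 1.5 equiv | 10 mM | run made earlier |  |
| grey | 5 mM | 1.5 equiv | 10 mM | run made earlier |  |
| teal | 7.5 mM | 1.5 equiv | 10 mM | run made earlier |  |
| dusk | 10 mM | 1.50 equiv (fed, over 2.50 h) | 10.0 mM | all but partner at the start; partner goes in evenly over 2.50 h, the run ends at 5.0 h | 5.0 h |
| spring | 10 mM (fed, over 2.50 h) | 1.50 equiv | 10.0 mM | a stirred flask in which substrate is dosed at a steady rate over 2.50 h without added volume, worked up at 5.0 h | 5.0 h |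
| noon | 10 mM | 1.50 equiv | 10.0 mM | one stirred flow tank at steady state, fed with the mixture as stated, mean residence time 5.0 h |  |
| autumn | 10 mM | 1.50 equiv | 10.0 mM | a closed flask charged with all of it at once and left for 5.0 h | 5.0 h |

- violet (time / h: open intermediate / %, product / %, substrate / %): 0.250: 26, 0, 71; 0.417: 37, 5, 60; 0.833: 59, 6, 33; 1.50: 74, 11, 16; 3.00: 69, 31, 4
- grey (time / h: open intermediate / %, product / %, substrate / %): 0.417: 40, 1, 62; 0.833: 59, 5, 35; 1.33: 75, 7, 19; 2.50: 81, 15, 3; 5.00: 56, 36, 0
- teal (time / h: open intermediate / %, product / %, substrate / %): 0.417: 37, 0, 58; 0.833: 57, 3, 36; 1.33: 73, 8, 20; 2.50: 77, 22, 5; 5.00: 59, 43, 0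

(each reading ± 2 percentage points)

- the stated concentrations are those of everything mixed, before any reaction; amounts are the same in each set-up
- the earlier runs were read with a standard deviation of 2 percentage points
- the feed brings no volume worth counting
- the earlier runs were made in a closed, stirred flask

- the set-up with the highest amount of open intermediate at the outlet or at the end, in percent of the substrate put in ("none" if the first two lie within 2 percentage points) (dusk / spring / noon / autumn / none)
- amount of open intermediate at the outlet or at the end, in percent of the substrate put in, dusk
- amount of open intermediate at the outlet or at the end, in percent of the substrate put in, spring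
- amount of open intermediate at the outlet or at the end, in percent of the substrate put in, noon
- amount of open intermediate at the outlet or at the end, in percent of the substrate put in, autumn

In violet, substrate is down to 4% at 3.00 h, and open intermediate plus product add up to 100%, so I take the end of a flask as the charge split between those two. Up to that reading, violet made product at 0.103 h⁻¹ on average, as a fraction of the charge. I assume that product grows with the time partner has been present, not with [open intermediate]. The mean stay of partner in dusk is 3.75 h; I call this mean stay the partner time.

For dusk, the ceiling comes from counting the whole feed as arriving at its end, a stay of 2.50 h, which leaves 74.2% open intermediate. The floor comes from counting it as present from the start, a stay of 5.0 h, which leaves 48.3%. For the even feed my estimate is 61.2%. Spring and autumn hold partner for 5.0 h, so my rule puts both on that floor and dusk above them. It doesn't reach noon.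

The forecast names spring as best, with dusk 55%, spring 59%, noon 48% and autumn 52%, holding of spring that “late substrate shortens intermediate lifetime”. Its dusk lies inside my bracket but below my estimate, and we part on the best flask.

The flasks give dusk 64.3%, spring 54.5%, noon 48.7% and autumn 53.7%; dusk is highest and inside the bracket.

    second intermediate + capture agent → trapped intermediate (k = 9.70 L mol⁻¹ h⁻¹)
    substrate → open intermediate (k = 1.20 h⁻¹)
    open intermediate + second intermediate → product (k = 180 L mol⁻¹ h⁻¹)
    partner → second intermediate (k = 0.0980 h⁻¹)

In dusk at 0.576 h, the product step gives second intermediate a half-life of 0.77 h, shorter than the 7.1 h half-life of partner by its own turning; of these two steps on the way to product, the turning of partner is the slower, the rate-limiting step. At 5.00 h in dusk, second intermediate goes to product 12 times as fast as to trapped intermediate. Per hour of partner time, dusk made 0.0945 h⁻¹ of the charge as product and autumn 0.0920 h⁻¹. Dusk left until 8.0 h has a partner time of 6.75 h and made 0.0872 h⁻¹.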